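**Plan**

- Retrosynthesis: C17 is cut from C8 (one-carbon homologation of a C8 ketone), the enoate is cut at C14–C15 and C13–C16 (alkynoate plus methyl cuprate) and at C13≡C14 (alkyne from the C13 aldehyde), then both C4 methyl groups and the C4=C5 aldol bond of ring A are removed. Ring B remains and is cut at C9–C11 and C1–C10 in one operation.
- Forward: ring B is a 4-silyloxy-2-methylcyclohexenone. The key step attaches the C11–C13 acetal chain to C9 and the four-carbon ketone chain to C10, ring A then closes by aldol condensation, and the side chain and C17 are completed last.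
- Enabling feature: C8, C9 and C10 are contiguous on ring B with the C9 chain trans both to the C8 substituent and to C1. This is the pattern that anti conjugate addition next to a C8 silyl ether, followed by anti trapping of the C5=C10 enolate, produces.
- Stereochemistry: the C8 oxygen comes from a lipase resolution and is relayed to C9 and then C10. C3 is set by axial hydride delivery, C5 by hydrogenation anti to the angular methyl, the final C8 centre by equilibration of the aldehyde, and the 13Z alkene by syn carbocupration.

Key step: step 6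

Remark: atoms carry labdane numbers and α/β refer to the usual drawing with ring A on the left (target: 10α-CH3, 9α side chain, 8β-CHO, 5β-H, 3α-OH, an ent-labdane pattern); the tetrahydropyranyl ethers are carried as mixtures at the acetal carbon and the methyl enol ethers as E/Z mixtures, neither of which reaches the target.

**Route**

Step 1
Reactants: 1 3-ethoxy-2-methylcyclohex-2-en-1-one
Product: 2 rac-6-acetoxy-3-ethoxy-2-methylcyclohex-2-en-1-one
Conditions: Mn(OAc)3·2H2O (3 equiv), benzene/AcOH (10:1), reflux
Reagents that add atoms: manganese triacetate, CC(=O)O[Mn](OC(C)=O)OC(C)=O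
Why: α′-Acetoxylation of a β-alkoxy enone by trivalent manganese should take place at C6, the only position that forms the cross-conjugated enolate (C2 is fully substituted), and introduces as a racemate the oxygen that becomes the C8 control element.

Step 2
Reactants: 2 rac-6-acetoxy-3-ethoxy-2-methylcyclohex-2-en-1-one
Product: 4 rac-4-hydroxy-2-methylcyclohex-2-en-1-one, via allylic diol 3 (not isolated)
Conditions: LiAlH4, Et2O, 0 °C; then 1 M HCl, THF, rt
Reagents that add atoms: water, O
Why: 1,2-Reduction of the vinylogous ester (the acetate is cleaved in the same operation) followed by acid hydrolysis of the enol ether with loss of the allylic hydroxyl is the Stork–Danheiser carbonyl transposition, which turns the α′-oxygen of 2 into the γ-oxygen of a 2-methyl enone.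

Step 3
Reactants: 4 rac-4-hydroxy-2-methylcyclohex-2-en-1-one
Product: 5 (S)-4-hydroxy-2-methylcyclohex-2-en-1-one
Conditions: lipase from Burkholderia cepacia (lipase PS), vinyl acetate, t-BuOMe, 30 °C, stopped just beyond half conversion; chromatography
Reagents that add atoms: none
Why: Lipase-catalysed kinetic resolution by irreversible transesterification, in which the (R)-alcohol (alkene branch as the large substituent) should be acetylated faster, so that the unreacted (S)-alcohol is recovered in high enantiomeric purity once conversion passes one half.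

Step 4
Reactants: 5 (S)-4-hydroxy-2-methylcyclohex-2-en-1-one
Product: 6 (S)-4-(tert-butyldimethylsilyloxy)-2-methylcyclohex-2-en-1-one
Conditions: TBSCl (1.2 equiv), imidazole (2.5 equiv), DMF, rt
Reagents that add atoms: tert-butyldimethylsilyl chloride, CC(C)(C)[Si](C)(C)Cl
Why: Standard silylation of a secondary allylic alcohol installs the bulky ether that steers the conjugate addition and withstands the basic steps up to the C8 oxidation.

Step 5
Reactants: 7 2-(2-bromoethyl)-1,3-dioxolane
Product: 8 [2-(1,3-dioxolan-2-yl)ethyl]magnesium bromide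
Conditions: Mg turnings (I2 crystal), THF, 25–30 °C; solution used at once
Reagents that add atoms: magnesium, [Mg]
Why: Grignard formation from a primary bromide, held near ambient temperature because this β-acetal organomagnesium reagent decomposes on heating.

Step 6
Reactants: 6 (S)-4-(tert-butyldimethylsilyloxy)-2-methylcyclohex-2-en-1-one; 8 [2-(1,3-dioxolan-2-yl)ethyl]magnesium bromide; 9 3-(trimethylsilyl)but-3-en-2-one
Product: 11 (2S,3S,4S)-4-(tert-butyldimethylsilyloxy)-3-[2-(1,3-dioxolan-2-yl)ethyl]-2-methyl-2-[3-oxo-2-(trimethylsilyl)butyl]cyclohexan-1-one, via magnesium enolate 10 (not isolated)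
Conditions: 8 (1.3 equiv), CuBr·SMe2 (10 mol%), THF, −78 → −40 °C; then 9 (1.5 equiv), −78 → −20 °C; NH4Cl (aq)
Reagents that add atoms: none
Why: Transmetalation of 8 to CuBr·SMe2 gives an organocopper species of monovalent copper that adds 1,4 to enone 6 and leaves the regiodefined bromomagnesium enolate 10 (C5=C10), which then adds in Michael fashion to the α-silyl enone 9; the closest known reaction type is conjugate addition with enolate trapping by an α-silyl vinyl ketone, the first half of a Robinson annulation. No ring closes in this step. C9 is set by the C8 silyloxy group, which sits pseudoaxial in the reacting half-chair so that the nucleophile enters axially on the opposite (α) face, and C10 is set by the new C9 chain, which shields the α face of the enolate so that C1 is attached from the β face and the methyl group ends cis to the chain. The step needs C-alkylation at C10 without proton transfer to C6 and without oligomerisation of the acceptor: the first is secured by keeping the enolate cold and free of proton sources until 9 is added, the second by the trimethylsilyl group, which stabilises the adduct carbanion and hinders a further Michael addition. The silyl-bearing carbon of 11 is formed as a mixture, which is of no consequence because silicon is removed in step 7.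

Step 7
Reactants: 11 ring B α-silyl 1,5-diketone
Product: 14 (4aS,5S,6S)-6-(tert-butyldimethylsilyloxy)-5-[2-(1,3-dioxolan-2-yl)ethyl]-4a-methyl-4,4a,5,6,7,8-hexahydronaphthalen-2(3H)-one, via desilylated diketone 12 (not isolated), via ketol 13 (not isolated)
Conditions: NaOMe (2 equiv), MeOH, rt → 60 °C
Reagents that add atoms: none
Why: Methoxide cleaves the C–Si bond α to the ketone, the freed methyl ketone closes ring A by a 6-(enolendo)-exo-trig aldol addition of C4 to the C5 carbonyl, and E1cB loss of water gives the conjugated enone (completion of the Robinson annulation), while the C8 silyl ether, being γ to the ring ketone, can neither eliminate nor epimerise.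

Step 8
Reactants: 14 ring A/B Δ4-3-ketone
Product: 16 4,4-dimethyl-Δ5-3-ketone (8β-OTBS, 9α-dioxolanylethyl, 10α-CH3), via 4-monomethyl ketone 15 (not isolated)
Conditions: KOt-Bu (3.5 equiv), t-BuOH/THF, rt; MeI (6 equiv), 0 °C → rt
Reagents that add atoms: iodomethane, CI
Why: Deconjugative α,α-dialkylation of an enone, in which the extended dienolate is methylated twice at C4, installs the gem-dimethyl group and moves the double bond to C5=C6.

Step 9
Reactants: 16 4,4-dimethyl-Δ5-3-ketone
Product: 17 3α-hydroxy-4,4-dimethyl-Δ5 compound (8β-OTBS, 9α-dioxolanylethyl, 10α-CH3)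
Conditions: NaBH4, MeOH, 0 °C
Reagents that add atoms: none
Why: Borohydride reduction of the hindered cyclohexanone by axial attack on the β face, away from the axial 4α-methyl group, should give the equatorial 3α-alcohol cis to the C10 methyl, as is general for 4,4-dimethyl-3-ketones of this ring system.

Step 10
Reactants: 17 3α-hydroxy-Δ5 compound
Product: 18 trans-decalin alcohol (3α-OH, 5β-H, 8β-OTBS, 9α-dioxolanylethyl, 10α-CH3)
Conditions: H2 (4 bar), 10% Pd/C, EtOAc, rt
Reagents that add atoms: none
Why: Heterogeneous hydrogenation should add hydrogen syn to the β face of C5=C6, because the α face is blocked by the axial methyl groups at C4 and C10, which gives the trans ring fusion with H5 anti to the angular methyl.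

Step 11
Reactants: 18 trans-decalin alcohol
Product: 19 C13 aldehyde (3-oxopropyl chain at C9; 3α-OH, 8β-OTBS)
Conditions: PPTS (0.3 equiv), acetone/H2O (10:1), 60 °C
Reagents that add atoms: water, O
Why: Mild acid-catalysed hydrolysis of the dioxolane (driven by transacetalisation to acetone) frees the aldehyde under conditions that a secondary tert-butyldimethylsilyl ether should tolerate.

Step 12
Reactants: 19 C13 aldehyde
Product: 20 terminal alkyne (but-3-ynyl chain at C9; 3α-OH, 8β-OTBS)
Conditions: dimethyl (1-diazo-2-oxopropyl)phosphonate (1.5 equiv), K2CO3 (2 equiv), MeOH, 0 °C → rt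
Reagents that add atoms: dimethyl (1-diazo-2-oxopropyl)phosphonate, COP(=O)(OC)C(=[N+]=[N-])C(C)=O
Why: Seyferth–Gilbert homologation in its Ohira–Bestmann form converts the aldehyde into the C13≡C14 alkyne under mild base that leaves the free C3 hydroxyl and the silyl ether untouched.

Step 13
Reactants: 20 terminal alkyne
Product: 21 3α-O-tetrahydropyranyl ether of 20
Conditions: 3,4-dihydro-2H-pyran (2 equiv), PPTS (0.1 equiv), CH2Cl2, rt
Reagents that add atoms: 3,4-dihydro-2H-pyran, C1=COCCC1
Why: Acid-catalysed addition of the C3 alcohol to the enol ether gives an acetal that withstands fluoride, oxidant, ylide, organolithium and cuprate and is lost in the final acidic step without a separate deprotection.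

Step 14
Reactants: 21 tetrahydropyranyl ether
Product: 22 8β-alcohol (3α-OTHP, but-3-ynyl chain)
Conditions: n-Bu4NF (3 equiv), THF, rt → 45 °C
Reagents that add atoms: none
Why: Fluoride-induced cleavage of the Si–O bond frees the C8 hydroxyl while the C3 acetal and the alkyne are inert.

Step 15
Reactants: 22 8β-alcohol
Product: 23 8-ketone (3α-OTHP, but-3-ynyl chain)
Conditions: (n-Pr4N)RuO4 (5 mol%), N-methylmorpholine N-oxide (1.5 equiv), 4 Å molecular sieves, CH2Cl2, rt
Reagents that add atoms: none
Why: Ley–Griffith oxidation of the only free alcohol gives the C8 ketone under neutral conditions, and C9, now α to a carbonyl, already carries its chain in the stable equatorial position.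

Step 16
Reactants: 23 8-ketone
Product: 24 17-methoxy-8(17)-ene (methyl enol ether; 3α-OTHP, but-3-ynyl chain)
Conditions: MeOCH2PPh3Cl (4 equiv), KN(SiMe3)2 (3.8 equiv), THF, 0 °C; then 23, 0 °C → rt
Reagents that add atoms: (methoxymethyl)triphenylphosphonium chloride, [Cl-].COC[P+](c1ccccc1)(c1ccccc1)c1ccccc1
Why: Wittig methoxymethylenation of the cyclohexanone attaches C17 as a methyl enol ether, a masked aldehyde that survives the basic and organometallic steps that follow and is introduced before any ester is present.

Step 17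
Reactants: 24 methyl enol ether
Product: 26 methyl alkynoate (C15 ester on C14; enol ether and OTHP retained), via lithium acetylide 25 (not isolated)
Conditions: n-BuLi (1.1 equiv), THF, −78 °C; ClCO2Me (1.5 equiv), −78 → 0 °C
Reagents that add atoms: methyl chloroformate, COC(=O)Cl
Why: Deprotonation of the terminal alkyne, the only acidic site left, and acylation of the acetylide by the chloroformate gives the alkynoate that carries C15.

Step 18
Reactants: 26 methyl alkynoate
Product: 28 methyl (13Z)-enoate (enol ether and OTHP retained), via alkenylcuprate 27 (not isolated)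
Conditions: Me2CuLi (1.5 equiv, from CuI and MeLi), THF, −78 °C; MeOH, −78 °C; then NH4Cl/NH3 (aq)
Reagents that add atoms: lithium dimethylcuprate, [Li+].C[Cu-]C
Why: Conjugate addition of the cuprate to the alkynoate is a syn carbocupration, so protonation of the alkenylcopper intermediate at −78 °C, before it can isomerise through the allenoate, places the C16 methyl cis to H14 and the C12 chain cis to the ester, which is the 13Z geometry.

Step 19
Reactants: 28 methyl (13Z)-enoate
Product: 30 methyl (2Z)-5-[(1R,2S,4aS,6R,8aS)-2-formyl-6-hydroxy-5,5,8a-trimethyldecahydronaphthalen-1-yl]-3-methylpent-2-enoate (target), via axial C8 aldehyde 29 (not isolated)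
Conditions: 1 M HCl/THF (1:4), rt → 40 °C
Reagents that add atoms: water, O
Why: Aqueous acid hydrolyses the enol ether to the C17 aldehyde and the tetrahydropyranyl acetal to the C3 alcohol, and the aldehyde, expected to form first mainly by protonation of C8 from the open β face, should equilibrate through its enol to the equatorial 8β-formyl epimer trans to the C9 chain, in which the 1,3-diaxial contact with the C10 methyl is relieved.

**Compound list**

1 | 3-ethoxy-2-methylcyclohex-2-en-1-one | CCOC1=C(C)C(=O)CCC1 | starting material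
2 | rac-6-acetoxy-3-ethoxy-2-methylcyclohex-2-en-1-one | CCOC1=C(C)C(=O)C(OC(C)=O)CC1 | intermediate
3 | 3-ethoxy-2-methylcyclohex-2-ene-1,6-diol (mixture of stereoisomers) | CCOC1=C(C)C(O)C(O)CC1 | intermediate (not isolated)
4 | rac-4-hydroxy-2-methylcyclohex-2-en-1-one | CC1=CC(O)CCC1=O | intermediate
5 | (S)-4-hydroxy-2-methylcyclohex-2-en-1-one | CC1=C[C@@H](O)CCC1=O | intermediate
6 | (S)-4-(tert-butyldimethylsilyloxy)-2-methylcyclohex-2-en-1-one | CC1=C[C@@H](O[Si](C)(C)C(C)(C)C)CCC1=O | intermediate
7 | 2-(2-bromoethyl)-1,3-dioxolane | BrCCC1OCCO1 | starting material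
8 | [2-(1,3-dioxolan-2-yl)ethyl]magnesium bromide | Br[Mg]CCC1OCCO1 | intermediate
9 | 3-(trimethylsilyl)but-3-en-2-one | CC(=O)C(=C)[Si](C)(C)C | starting material
10 | bromomagnesium C5=C10 enolate of (3S,4S)-4-(tert-butyldimethylsilyloxy)-3-[2-(1,3-dioxolan-2-yl)ethyl]-2-methylcyclohexanone | O1CCOC1CC[C@@H]2[C@@H](O[Si](C)(C)C(C)(C)C)CCC(O[Mg]Br)=C2C | intermediate (not isolated)
11 | (2S,3S,4S)-4-(tert-butyldimethylsilyloxy)-3-[2-(1,3-dioxolan-2-yl)ethyl]-2-methyl-2-[3-oxo-2-(trimethylsilyl)butyl]cyclohexan-1-one (mixture at the silyl-bearing carbon) | O1CCOC1CC[C@@H]2[C@@H](O[Si](C)(C)C(C)(C)C)CCC(=O)[C@@]2(C)CC([Si](C)(C)C)C(C)=O | intermediate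
12 | (2S,3S,4S)-4-(tert-butyldimethylsilyloxy)-3-[2-(1,3-dioxolan-2-yl)ethyl]-2-methyl-2-(3-oxobutyl)cyclohexan-1-one | O1CCOC1CC[C@@H]2[C@@H](O[Si](C)(C)C(C)(C)C)CCC(=O)[C@@]2(C)CCC(C)=O | intermediate (not isolated)
13 | 5-hydroxy-3-ketone (ring A ketol; 8β-OTBS, 9α-dioxolanylethyl, 10α-CH3) | O1CCOC1CC[C@@H]2[C@@H](O[Si](C)(C)C(C)(C)C)CCC3(O)CC(=O)CC[C@@]23C | intermediate (not isolated)
14 | (4aS,5S,6S)-6-(tert-butyldimethylsilyloxy)-5-[2-(1,3-dioxolan-2-yl)ethyl]-4a-methyl-4,4a,5,6,7,8-hexahydronaphthalen-2(3H)-one (Δ4-3-ketone; 8β-OTBS, 9α-chain, 10α-CH3) | O1CCOC1CC[C@@H]2[C@@H](O[Si](C)(C)C(C)(C)C)CCC3=CC(=O)CC[C@@]23C | intermediate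
15 | 4-methyl-Δ5-3-ketone (one methyl at C4; other centres as in 14) | O1CCOC1CC[C@@H]2[C@@H](O[Si](C)(C)C(C)(C)C)CC=C3C(C)C(=O)CC[C@@]23C | intermediate (not isolated)
16 | 4,4-dimethyl-Δ5-3-ketone (8β-OTBS, 9α-dioxolanylethyl, 10α-CH3) | O1CCOC1CC[C@@H]2[C@@H](O[Si](C)(C)C(C)(C)C)CC=C3C(C)(C)C(=O)CC[C@@]23C | intermediate
17 | 3α-hydroxy-4,4-dimethyl-Δ5 compound (8β-OTBS, 9α-dioxolanylethyl, 10α-CH3) | O1CCOC1CC[C@@H]2[C@@H](O[Si](C)(C)C(C)(C)C)CC=C3C(C)(C)[C@H](O)CC[C@@]23C | intermediate
18 | trans-decalin alcohol (3α-OH, 5β-H, 8β-OTBS, 9α-dioxolanylethyl, 10α-CH3) | O1CCOC1CC[C@@H]2[C@@H](O[Si](C)(C)C(C)(C)C)CC[C@@H]3C(C)(C)[C@H](O)CC[C@@]23C | intermediate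
19 | C13 aldehyde (9α-(3-oxopropyl); 3α-OH, 5β-H, 8β-OTBS, 10α-CH3) | O=CCC[C@@H]1[C@@H](O[Si](C)(C)C(C)(C)C)CC[C@@H]2C(C)(C)[C@H](O)CC[C@@]12C | intermediate
20 | terminal alkyne (9α-(but-3-ynyl); 3α-OH, 8β-OTBS) | C#CCC[C@@H]1[C@@H](O[Si](C)(C)C(C)(C)C)CC[C@@H]2C(C)(C)[C@H](O)CC[C@@]12C | intermediate
21 | 3α-O-tetrahydropyranyl ether of 20 | C#CCC[C@@H]1[C@@H](O[Si](C)(C)C(C)(C)C)CC[C@@H]2C(C)(C)[C@H](OC3CCCCO3)CC[C@@]12C | intermediate
22 | 8β-alcohol (3α-OTHP, 9α-(but-3-ynyl)) | C#CCC[C@@H]1[C@@H](O)CC[C@@H]2C(C)(C)[C@H](OC3CCCCO3)CC[C@@]12C | intermediate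
23 | 8-ketone (3α-OTHP, 9α-(but-3-ynyl)) | C#CCC[C@@H]1C(=O)CC[C@@H]2C(C)(C)[C@H](OC3CCCCO3)CC[C@@]12C | intermediate
24 | 17-methoxy-8(17)-ene (methyl enol ether, E/Z mixture; 3α-OTHP, 9α-(but-3-ynyl)) | C#CCC[C@@H]1C(=COC)CC[C@@H]2C(C)(C)[C@H](OC3CCCCO3)CC[C@@]12C | intermediate
25 | lithium acetylide of 24 | [Li]C#CCC[C@@H]1C(=COC)CC[C@@H]2C(C)(C)[C@H](OC3CCCCO3)CC[C@@]12C | intermediate (not isolated)
26 | methyl alkynoate (C13≡C14–CO2Me; enol ether and 3α-OTHP retained) | COC(=O)C#CCC[C@@H]1C(=COC)CC[C@@H]2C(C)(C)[C@H](OC3CCCCO3)CC[C@@]12C | intermediate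
27 | lithium alkenyl(methyl)cuprate (copper on C14, cis to the C16 methyl) | [Li+].COC(=O)/C([Cu-]C)=C(/C)CC[C@@H]1C(=COC)CC[C@@H]2C(C)(C)[C@H](OC3CCCCO3)CC[C@@]12C | intermediate (not isolated)
28 | methyl (13Z)-enoate (enol ether and 3α-OTHP retained) | COC(=O)/C=C(/C)CC[C@@H]1C(=COC)CC[C@@H]2C(C)(C)[C@H](OC3CCCCO3)CC[C@@]12C | intermediate
29 | 8α-formyl (axial) epimer of the target | COC(=O)/C=C(/C)CC[C@@H]1[C@H](C=O)CC[C@@H]2C(C)(C)[C@H](O)CC[C@@]12C | intermediate (not isolated)
30 | methyl (2Z)-5-[(1R,2S,4aS,6R,8aS)-2-formyl-6-hydroxy-5,5,8a-trimethyldecahydronaphthalen-1-yl]-3-methylpent-2-enoate | COC(=O)/C=C(/C)CC[C@@H]1[C@@H](C=O)CC[C@@H]2C(C)(C)[C@H](O)CC[C@@]12C | target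

**Count and risks**

Total step count: 19. Longest linear sequence: 18 steps (steps 1–4 and 6–19); step 5 is a one-step side branch.

Steps most likely to fail:

1. Step 6. The magnesium enolate may add too slowly to the acceptor, so that proton transfer scrambles the enolate or the acceptor oligomerises. Fallback: the two bond formations are separated. The copper-catalysed addition of 8 to 6 is run in the presence of Me3SiCl to give the trimethylsilyl enol ether of the conjugate adduct F1, which is isolated. MeLi in THF at 0 °C then releases the salt-free lithium enolate F2, which is more reactive than the magnesium enolate and is combined with 9 at −78 °C to give 11, where the route is rejoined.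

2. Step 10. Hydrogenation of the hindered C5=C6 bond may stall or show poor facial selectivity, and the double methylation of step 8 that precedes it may be inefficient. Fallback: the ring fusion is set by dissolving-metal reduction instead. Enolate 10 (from 6 and 8 as in step 6) is trapped with 2-(trimethylsilyl)pent-1-en-3-one to give the α-silyl ethyl ketone adduct F3. NaOMe in MeOH closes ring A to the 4-methyl-Δ4-3-ketone F4. Li in NH3/THF with one equivalent of t-BuOH gives the trans-fused lithium enolate F5, which MeI methylates at C4 to give the saturated 4,4-dimethyl-3-ketone F6 (reductive alkylation of an enone). NaBH4 as in step 9 then gives 18; steps 8 and 10 are not needed on this path.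

3. Step 16. Enolisation of the α-branched C8 ketone by the basic ylide may outrun addition, leaving the ketone unconverted. Fallback: C17 is introduced by Peterson olefination. [Methoxy(trimethylsilyl)methyl]lithium (from (methoxymethyl)trimethylsilane and s-BuLi, one extra equivalent being consumed by the alkyne C–H) adds to 23 to give the β-hydroxysilane F7, and KH in THF brings about the syn elimination that gives 24, where the route is rejoined.

**Further compounds**

F1 | step 6 | trimethylsilyl enol ether of the conjugate adduct (C5=C10) | O1CCOC1CC[C@@H]2[C@@H](O[Si](C)(C)C(C)(C)C)CCC(O[Si](C)(C)C)=C2C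
F2 | step 6 | lithium enolate (C5=C10) | O1CCOC1CC[C@@H]2[C@@H](O[Si](C)(C)C(C)(C)C)CCC(O[Li])=C2C
F3 | step 10 | α-silyl ethyl ketone adduct | O1CCOC1CC[C@@H]2[C@@H](O[Si](C)(C)C(C)(C)C)CCC(=O)[C@@]2(C)CC([Si](C)(C)C)C(=O)CC
F4 | step 10 | 4-methyl-Δ4-3-ketone | O1CCOC1CC[C@@H]2[C@@H](O[Si](C)(C)C(C)(C)C)CCC3=C(C)C(=O)CC[C@@]23C
F5 | step 10 | trans-fused lithium enolate | O1CCOC1CC[C@@H]2[C@@H](O[Si](C)(C)C(C)(C)C)CC[C@@H]3C(C)=C(O[Li])CC[C@@]23C
F6 | step 10 | saturated 4,4-dimethyl-3-ketone | O1CCOC1CC[C@@H]2[C@@H](O[Si](C)(C)C(C)(C)C)CC[C@@H]3C(C)(C)C(=O)CC[C@@]23C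
F7 | step 16 | β-hydroxysilane | C#CCC[C@@H]1C(O)(C(OC)[Si](C)(C)C)CC[C@@H]2C(C)(C)[C@H](OC3CCCCO3)CC[C@@]12C
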